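The route rests on cutting the bond between C1 of ring A (the 3-hydroxy-2-prenylphenyl ring) and the ketone carbon, which stays on ring B (the prenylated phloroglucinol ring) as a formyl group. The key step, a phenoxide-directed palladium-catalysed formyl C–H arylation, exploits the ring-B C2–OH ortho to that carbon. This hydroxyl binds the arylpalladium made from a ring-A iodide, a five-membered palladacycle (Pd, O, C2, C1, acyl C) forms, and reductive elimination gives the diaryl ketone directly at the ketone oxidation level. Its precursors are a 3-prenylphloroglucinaldehyde with one free ortho-OH and 1-iodo-3-(methoxymethoxy)-2-prenylbenzene; neither is a preformed organometallic or an activated acid derivative.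

Key step: step 5

Remark: the target has no stereocentre and no stereogenic double bond (both alkenes end in CMe2). It is therefore achiral and no enantiocontrol is needed.

Step 1
Reactants: 1 3-iodophenol
Product: 2 1-iodo-3-(methoxymethoxy)benzene
Conditions: NaH, DMF, 0 °C; MOMCl, 0 °C → rt
Reagents that add atoms: chloromethyl methyl ether (MOMCl), COCCl
Why: Williamson-type O-alkylation of the sodium phenoxide with the very reactive α-chloro ether should install an acetal that is stable to base and later directs metalation.

Step 2
Reactants: 2 1-iodo-3-(methoxymethoxy)benzene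
Product: 5 1-iodo-3-(methoxymethoxy)-2-(3-methylbut-2-en-1-yl)benzene, via aryllithium 3 (not isolated), via arylcopper 4 (not isolated)
Conditions: LDA (commercial solution), THF, −78 °C; CuBr·SMe2 (1 equiv), −78 °C; prenyl bromide, −78 → 0 °C
Reagents that add atoms: prenyl bromide (1-bromo-3-methylbut-2-ene), CC(C)=CCBr
Why: Directed ortho-metalation should remove the most acidic proton, C2–H between the chelating OMOM group and the inductively acidifying iodine, without iodine–lithium exchange, and transmetalation to copper at −78 °C should suppress loss of LiI to the aryne and give SN2 allylic substitution at the unhindered CH2 of prenyl bromide.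

Step 3
Reactants: 6 2,4,6-trihydroxybenzaldehyde
Product: 7 2,4,6-trihydroxy-3-(3-methylbut-2-en-1-yl)benzaldehyde
Conditions: KOH (1 equiv), H2O, 0 °C; prenyl bromide (0.9 equiv), 0 °C → rt
Reagents that add atoms: prenyl bromide (1-bromo-3-methylbut-2-ene), CC(C)=CCBr
Why: C-alkylation of an ambident phloroglucinol phenoxide should occur because in water the oxygen atoms are hydrogen-bonded, so the soft allylic bromide is attacked by ring carbon C3 (equivalent to C5), the dienone tautomerises back to the arene, and a deficit of bromide limits double prenylation.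

Step 4
Reactants: 7 2,4,6-trihydroxy-3-(3-methylbut-2-en-1-yl)benzaldehyde
Product: 8 2-hydroxy-4,6-bis(methoxymethoxy)-3-(3-methylbut-2-en-1-yl)benzaldehyde
Conditions: MOMCl (2.1 equiv), i-Pr2NEt, CH2Cl2, 0 °C → rt
Reagents that add atoms: chloromethyl methyl ether (MOMCl), COCCl
Why: In this selective MOM protection (O-alkylation) O4–H and the less hindered O6–H should react, while the C2–OH, hydrogen-bonded to the formyl oxygen and flanked by the prenyl group, stays free; the site of the second MOM group is not critical, since either ortho hydroxyl can direct step 5 and all MOM groups fall in step 6.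

Step 5
Reactants: 5 1-iodo-3-(methoxymethoxy)-2-(3-methylbut-2-en-1-yl)benzene; 8 2-hydroxy-4,6-bis(methoxymethoxy)-3-(3-methylbut-2-en-1-yl)benzaldehyde
Product: 9 [2-hydroxy-4,6-bis(methoxymethoxy)-3-(3-methylbut-2-en-1-yl)phenyl][3-(methoxymethoxy)-2-(3-methylbut-2-en-1-yl)phenyl]methanone
Conditions: PdCl2 (10 mol %), LiCl (0.5 equiv), Na2CO3 (2 equiv), DMF, 100 °C, Ar
Reagents that add atoms: none
Why: Oxidative addition of Pd(0) into the C–I bond of 5 gives an arylpalladium(II) iodide, the sodium phenoxide of 8 displaces iodide at palladium, the formyl C–H bond thus held next to the metal is cleaved with carbonate as proton acceptor to give a five-membered aroyl(aryl)oxapalladacycle, and C–C reductive elimination forms the ring-A C1–carbonyl bond and returns Pd(0). The closest known reaction type is the palladium-catalysed coupling of salicylaldehydes with aryl iodides to 2-hydroxybenzophenones under ligand-free PdCl2/LiCl/Na2CO3 conditions. No ring of the product is closed and no stereocentre is made, since the palladacycle is only transient. The step needs chemoselectivity for the formyl C–H bond over O-arylation, decarbonylation and insertion into the two prenyl alkenes: chelation by the single free C2–OH secures the first, decarbonylation would have to contract the chelate to a strained four-membered ring, and trisubstituted alkenes insert only slowly into aryl–Pd or Pd–O bonds. The MOM groups at O4, O6 and on ring A keep all other phenols away from palladium and are stable to carbonate at 100 °C.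

Step 6
Reactants: 9 [2-hydroxy-4,6-bis(methoxymethoxy)-3-(3-methylbut-2-en-1-yl)phenyl][3-(methoxymethoxy)-2-(3-methylbut-2-en-1-yl)phenyl]methanone
Product: 10 cudraphenone D
Conditions: HCl (cat.), MeOH, rt → 40 °C
Reagents that add atoms: none
Why: Acid-catalysed acetal solvolysis (MOM cleavage by transacetalisation to dimethoxymethane) should free the three phenols, because catalytic HCl in methanol near room temperature cleaves aryl MOM ethers faster than it protonates the trisubstituted alkenes, as is usual for prenylated polyphenols.

Compound list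
1 | 3-iodophenol | Oc1cccc(I)c1 | starting material
2 | 1-iodo-3-(methoxymethoxy)benzene | COCOc1cccc(I)c1 | intermediate
3 | [2-iodo-6-(methoxymethoxy)phenyl]lithium (not isolated) | [Li]c1c(I)cccc1OCOC | intermediate
4 | [2-iodo-6-(methoxymethoxy)phenyl]copper (not isolated) | [Cu]c1c(I)cccc1OCOC | intermediate
5 | 1-iodo-3-(methoxymethoxy)-2-(3-methylbut-2-en-1-yl)benzene | CC(C)=CCc1c(I)cccc1OCOC | intermediate
6 | 2,4,6-trihydroxybenzaldehyde | O=Cc1c(O)cc(O)cc1O | starting material
7 | 2,4,6-trihydroxy-3-(3-methylbut-2-en-1-yl)benzaldehyde | CC(C)=CCc1c(O)cc(O)c(C=O)c1O | intermediate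
8 | 2-hydroxy-4,6-bis(methoxymethoxy)-3-(3-methylbut-2-en-1-yl)benzaldehyde | CC(C)=CCc1c(O)c(C=O)c(OCOC)cc1OCOC | intermediate
9 | [2-hydroxy-4,6-bis(methoxymethoxy)-3-(3-methylbut-2-en-1-yl)phenyl][3-(methoxymethoxy)-2-(3-methylbut-2-en-1-yl)phenyl]methanone | CC(C)=CCc1c(OCOC)cccc1C(=O)c1c(O)c(CC=C(C)C)c(OCOC)cc1OCOC | intermediate
10 | cudraphenone D, [3-hydroxy-2-(3-methylbut-2-en-1-yl)phenyl][2,4,6-trihydroxy-3-(3-methylbut-2-en-1-yl)phenyl]methanone (achiral) | CC(C)=CCc1c(O)cccc1C(=O)c1c(O)cc(O)c(CC=C(C)C)c1O | target

Total step count: 6. Longest linear sequence: 4 steps (steps 1, 2, 5, 6). The ring-B branch (steps 3, 4, 5, 6) is equally long.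

Steps most likely to fail

Step 5. Formyl C–H cleavage at an aldehyde with two ortho substituents may be slow. Protodeiodination or homocoupling of the aryl iodide, decarbonylation of the aroylpalladium, or oxypalladation of the prenyl group next to the bound phenoxide could then take over.

The fallback forms the same bond by polar carbonyl addition at the alcohol oxidation level. It sets out from 5 and 8 and comes back to the route at 10.
- The last phenol of 8 is capped (NaH, MOMCl, DMF) to give 2,4,6-tris(methoxymethoxy)-3-(3-methylbut-2-en-1-yl)benzaldehyde F1.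
- Iodine–lithium exchange on 5 (n-BuLi, THF, −78 °C) gives [3-(methoxymethoxy)-2-(3-methylbut-2-en-1-yl)phenyl]lithium F2.
- F2 adds to F1 to give racemic [3-(methoxymethoxy)-2-(3-methylbut-2-en-1-yl)phenyl][2,4,6-tris(methoxymethoxy)-3-(3-methylbut-2-en-1-yl)phenyl]methanol F3.
- Oxidation with Dess–Martin periodinane/NaHCO3 gives [3-(methoxymethoxy)-2-(3-methylbut-2-en-1-yl)phenyl][2,4,6-tris(methoxymethoxy)-3-(3-methylbut-2-en-1-yl)phenyl]methanone F4.
- The conditions of step 6 remove all four MOM groups to give 10.

Step 2. The ortho-iodoaryllithium may lose LiI before it is trapped, metalation may stay incomplete, or allylic substitution may occur with transposition.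

The fallback places the prenyl group by a sigmatropic shift instead of an organometallic alkylation. It sets out from 1 and comes back at 5.
- Copper-catalysed O-alkylation with 3-chloro-3-methylbut-1-yne (CuCl2 cat., DBU, MeCN, 0 °C) gives 1-iodo-3-[(2-methylbut-3-yn-2-yl)oxy]benzene F5.
- Semihydrogenation over Lindlar catalyst with quinoline gives 1-iodo-3-[(2-methylbut-3-en-2-yl)oxy]benzene F6.
- Aromatic Claisen rearrangement (xylene, 140 °C), which a meta halogen biases toward the flanked ortho position, gives 3-iodo-2-(3-methylbut-2-en-1-yl)phenol F7 after chromatographic removal of the other ortho isomer.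
- MOM protection of F7 under the conditions of step 1 gives 5.

Step 6. Protonation of a prenyl alkene may be followed by capture by the neighbouring freed phenol (cyclisation to a chroman ring). The released formaldehyde equivalent may also alkylate the electron-rich ring B.

The fallback replaces acid solvolysis by a protecting-group exchange under buffered, non-acidic conditions and then a fluoride cleavage. It sets out from 9 and comes back at 10.
- TESOTf and 2,2′-bipyridyl (MeCN, 0 °C → rt) convert the three aryl MOM ethers directly into aryl triethylsilyl ethers and silylate the free C2–OH. This gives [3-(triethylsilyloxy)-2-(3-methylbut-2-en-1-yl)phenyl][2,4,6-tris(triethylsilyloxy)-3-(3-methylbut-2-en-1-yl)phenyl]methanone F8.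
- TBAF buffered with AcOH (THF, 0 °C) desilylates F8 to 10.

Further compounds
F1 | step 5 | 2,4,6-tris(methoxymethoxy)-3-(3-methylbut-2-en-1-yl)benzaldehyde | CC(C)=CCc1c(OCOC)c(C=O)c(OCOC)cc1OCOC
F2 | step 5 | [3-(methoxymethoxy)-2-(3-methylbut-2-en-1-yl)phenyl]lithium | [Li]c1cccc(OCOC)c1CC=C(C)C
F3 | step 5 | [3-(methoxymethoxy)-2-(3-methylbut-2-en-1-yl)phenyl][2,4,6-tris(methoxymethoxy)-3-(3-methylbut-2-en-1-yl)phenyl]methanol (racemic) | CC(C)=CCc1c(OCOC)cccc1C(O)c1c(OCOC)c(CC=C(C)C)c(OCOC)cc1OCOC
F4 | step 5 | [3-(methoxymethoxy)-2-(3-methylbut-2-en-1-yl)phenyl][2,4,6-tris(methoxymethoxy)-3-(3-methylbut-2-en-1-yl)phenyl]methanone | CC(C)=CCc1c(OCOC)cccc1C(=O)c1c(OCOC)c(CC=C(C)C)c(OCOC)cc1OCOC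
F5 | step 2 | 1-iodo-3-[(2-methylbut-3-yn-2-yl)oxy]benzene | C#CC(C)(C)Oc1cccc(I)c1
F6 | step 2 | 1-iodo-3-[(2-methylbut-3-en-2-yl)oxy]benzene | C=CC(C)(C)Oc1cccc(I)c1
F7 | step 2 | 3-iodo-2-(3-methylbut-2-en-1-yl)phenol | CC(C)=CCc1c(O)cccc1I
F8 | step 6 | [3-(triethylsilyloxy)-2-(3-methylbut-2-en-1-yl)phenyl][2,4,6-tris(triethylsilyloxy)-3-(3-methylbut-2-en-1-yl)phenyl]methanone | CC(C)=CCc1c(O[Si](CC)(CC)CC)cccc1C(=O)c1c(O[Si](CC)(CC)CC)c(CC=C(C)C)c(O[Si](CC)(CC)CC)cc1O[Si](CC)(CC)CC
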